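**Plan**

- Retrosynthesis: the C5–propenyl bond is cut first (triflate of a C5 phenol plus a propenylboronate). Ring A and the dihydrofuran ring are then opened together at C7a–C3a, C4–C5 and C5–C6, leaving a chromium alkoxycarbene with a 1-methoxyvinyl group on carbon and a homopropargylic alkoxy group on oxygen. The carbene C–O bond and the C2–C3 bond (aldehyde plus allenylmetal) are cut last.
- Enabling feature: ring A carries O1 on C7a, a methoxy group on C7 and its carbon substituent on C5, para to O1. With a hydroxyl at C5 this is a 4-alkoxyphenol, the arene that an alkenylcarbene, an alkyne and one CO ligand assemble.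
- Forward: C2–C3 is made in the open chain, the alcohol is hung on the carbene oxygen, and one thermal step closes the dihydrofuran ring (alkyne insertion) and then ring A (CO insertion, electrocyclisation). Triflation, Suzuki coupling and desilylation finish the route.
- Stereochemistry: C3 comes from (R)-but-3-yn-2-ol by chirality transfer through a (P)-allenylzinc, and C2 from the anti preference of its cyclic addition to the aldehyde. Both sit on the tether and are only carried through the ring-forming step. The E alkene is brought in by the boronate.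

Key step: step 6

Assumption: the five starting materials are purchased; [5-bromo-3-methoxy-2-(methoxymethoxy)phenyl]acetic acid, needed only in one fallback, is taken as an available building block; in SMILES the η6-bound Cr(CO)3 unit of the arene complex is written as a separate fragment.

**Route**

Step 1
Reactants: 1 3-hydroxy-4,5-dimethoxybenzaldehyde
Product: 2 3,4-dimethoxy-5-(triisopropylsilyloxy)benzaldehyde
Conditions: TIPSCl, imidazole, DMF, rt
Reagents that add atoms: triisopropylsilyl chloride, CC(C)[Si](Cl)(C(C)C)C(C)C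
Why: Imidazole-promoted O-silylation of the phenol gives a bulky aryl silyl ether that should tolerate the organozinc, acyl halide, triflation and aqueous-base steps and leave with fluoride at the end.

Step 2
Reactants: 3 (R)-but-3-yn-2-ol
Product: 4 (R)-but-3-yn-2-yl methanesulfonate
Conditions: MsCl, Et3N, CH2Cl2, −78 → 0 °C
Reagents that add atoms: methanesulfonyl chloride, CS(=O)(=O)Cl
Why: Mesylation takes place at oxygen, so the C–O stereocentre of the propargylic alcohol is not touched and the (R) configuration is kept.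

Step 3
Reactants: 2 3,4-dimethoxy-5-(triisopropylsilyloxy)benzaldehyde; 4 (R)-but-3-yn-2-yl methanesulfonate
Product: 6 (1S,2S)-1-[3,4-dimethoxy-5-(triisopropylsilyloxy)phenyl]-2-methylbut-3-yn-1-ol, via (P)-buta-1,2-dienyl(ethyl)zinc 5 (not isolated)
Conditions: Pd(OAc)2 (5 mol %), PPh3 (5 mol %), Et2Zn (3 equiv), THF, −78 → −20 °C; then 0.5 M HCl, 0 °C
Reagents that add atoms: none
Why: Marshall propargylation, in which zerovalent palladium (formed from Pd(OAc)2, PPh3 and Et2Zn) displaces the mesylate anti (SN2′), transmetallation gives the (P)-allenylzinc 5, and its cyclic SE2′ addition to the aldehyde with the aryl group anti to the allenyl methyl should set the methyl-bearing centre (later C3, S) by chirality transfer from 4 and the carbinol centre (later C2, S) by the anti preference of that transition state.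

Step 4
Reactants: 7 methyl vinyl ether; 8 hexacarbonylchromium Cr(CO)6
Product: 11 tetramethylammonium pentacarbonyl(2-methoxyprop-2-enoyl)chromate, via 1-methoxyvinyllithium 9 (not isolated), via lithium pentacarbonyl(2-methoxyprop-2-enoyl)chromate 10 (not isolated)
Conditions: t-BuLi, THF, −78 → 0 °C; Cr(CO)6, THF, −78 °C → rt; then Me4NBr, H2O, rt
Reagents that add atoms: tetramethylammonium bromide, C[N+](C)(C)C.[Br-]
Why: α-Lithiation of the enol ether and addition of the vinyllithium to a carbonyl ligand of Cr(CO)6 is the Fischer route to acylchromates, and exchange of lithium for tetramethylammonium gives a salt that can be dried and O-acylated cleanly.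

Step 5
Reactants: 11 tetramethylammonium pentacarbonyl(2-methoxyprop-2-enoyl)chromate; 6 (1S,2S)-1-[3,4-dimethoxy-5-(triisopropylsilyloxy)phenyl]-2-methylbut-3-yn-1-ol
Product: 13 pentacarbonyl{(1-methoxyethenyl)[(1S,2S)-1-[3,4-dimethoxy-5-(triisopropylsilyloxy)phenyl]-2-methylbut-3-yn-1-yloxy]methylidene}chromium (zerovalent chromium), via pentacarbonyl[acetoxy(1-methoxyethenyl)methylidene]chromium 12 (not isolated)
Conditions: 11 (1.5 equiv), AcBr, CH2Cl2, −40 °C; then 6, −40 → −10 °C, dark; cold filtration through silica, used at once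
Reagents that add atoms: none
Why: O-Acylation of the acylchromate gives the acyloxycarbene 12, and the alcohol then displaces acetate at the carbene carbon (alkoxy exchange of an acyloxycarbene, established for secondary alcohols such as menthol and for alkynols), a process that does not break the C–O bond of 6 and so keeps both stereocentres.

Step 6
Reactants: 13 pentacarbonyl{(1-methoxyethenyl)[(1S,2S)-1-[3,4-dimethoxy-5-(triisopropylsilyloxy)phenyl]-2-methylbut-3-yn-1-yloxy]methylidene}chromium
Product: 15 (2S,3S)-2-[3,4-dimethoxy-5-(triisopropylsilyloxy)phenyl]-7-methoxy-3-methyl-2,3-dihydro-1-benzofuran-5-ol, via tricarbonyl(η6-arene)chromium complex 14 (not isolated)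
Conditions: THF (0.01 M), 60 °C, argon, dark; then air, Et2O, rt
Reagents that add atoms: none
Why: Loss of one CO ligand lets the tethered alkyne bind chromium and insert into the Cr=C bond with its inner carbon on the carbene carbon (C7a–C3a), CO insertion at the new vinylcarbene carbon gives a chromium-bound dienylketene (C4–C5), and 6π electrocyclisation (C5–C6) followed by tautomerisation gives the C5 phenol, first as its Cr(CO)3 complex 14, which air decomplexes. The closest known reaction type is the intramolecular Dötz benzannulation of alkoxycarbene chromium complexes whose alkyne is tethered through the carbene oxygen by two carbons, here applied to an acyclic α-alkoxyvinyl carbene whose cyclic relatives (dihydropyranyl carbenes) are known to benzannulate. The dihydrofuran ring closes in the insertion step in a 5-exo-dig mode (C7a attacks the inner alkyne carbon and C4 stays outside the ring), and ring A closes by the disrotatory 6π electrocyclisation of the dienylketene. No stereocentre is formed: C2 and C3 lie on the saturated tether, take no part in the bond changes and are carried unchanged. The selectivity needed is regiochemical, since an untethered terminal alkyne would place its substituted carbon next to the CO-derived carbon, and the three-atom O1–C2–C3 tether overrides this by letting only the inner alkyne carbon reach the carbene carbon. High dilution disfavours intermolecular insertion, and THF as a donor solvent together with the alkenyl carbene favours CO insertion and phenol formation over cyclopentannulation.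

Step 7
Reactants: 15 (2S,3S)-2-[3,4-dimethoxy-5-(triisopropylsilyloxy)phenyl]-7-methoxy-3-methyl-2,3-dihydro-1-benzofuran-5-ol
Product: 16 (2S,3S)-2-[3,4-dimethoxy-5-(triisopropylsilyloxy)phenyl]-7-methoxy-3-methyl-2,3-dihydro-1-benzofuran-5-yl trifluoromethanesulfonate
Conditions: Tf2O, pyridine, CH2Cl2, 0 °C
Reagents that add atoms: trifluoromethanesulfonic anhydride, O=S(=O)(OS(=O)(=O)C(F)(F)F)C(F)(F)F
Why: O-Sulfonylation of the only free hydroxyl (the C5 phenol) turns it into a leaving group for cross-coupling, and the aryl silyl ether and the benzylic ether are inert to cold Tf2O buffered by pyridine.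

Step 8
Reactants: 16 (2S,3S)-2-[3,4-dimethoxy-5-(triisopropylsilyloxy)phenyl]-7-methoxy-3-methyl-2,3-dihydro-1-benzofuran-5-yl trifluoromethanesulfonate; 17 (E)-prop-1-enylboronic acid pinacol ester
Product: 18 triisopropyl{2,3-dimethoxy-5-[(2S,3S)-7-methoxy-3-methyl-5-[(E)-prop-1-enyl]-2,3-dihydro-1-benzofuran-2-yl]phenoxy}silane
Conditions: Pd(OAc)2 (5 mol %), SPhos (10 mol %), K3PO4, THF/H2O, 60 °C
Reagents that add atoms: none
Why: Suzuki–Miyaura coupling of an aryl triflate with an alkenylboronate goes with retention of alkene geometry, so the (E)-propenyl group is delivered as such, and the electron-rich biarylphosphine SPhos is chosen because oxidative addition into a triflate on an electron-rich ring is slow.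

Step 9
Reactants: 18 triisopropyl{2,3-dimethoxy-5-[(2S,3S)-7-methoxy-3-methyl-5-[(E)-prop-1-enyl]-2,3-dihydro-1-benzofuran-2-yl]phenoxy}silane
Product: 19 5-[(2S,3S)-7-methoxy-3-methyl-5-[(E)-prop-1-enyl]-2,3-dihydro-1-benzofuran-2-yl]-2,3-dimethoxyphenol (CNP0299956.1)
Conditions: Bu4NF, AcOH, THF, 0 °C → rt
Reagents that add atoms: none
Why: Fluoride-induced cleavage of the aryl O–Si bond (desilylation) frees the last phenol, and buffering with acetic acid keeps the medium near neutral so that neither the benzylic ether nor the propenyl group is disturbed.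

**Compound list**

1 | 3-hydroxy-4,5-dimethoxybenzaldehyde | O=Cc1cc(O)c(OC)c(OC)c1 | starting material
2 | 3,4-dimethoxy-5-(triisopropylsilyloxy)benzaldehyde | O=Cc1cc(O[Si](C(C)C)(C(C)C)C(C)C)c(OC)c(OC)c1 | intermediate
3 | (R)-but-3-yn-2-ol | C#C[C@@H](C)O | starting material
4 | (R)-but-3-yn-2-yl methanesulfonate | C#C[C@@H](C)OS(C)(=O)=O | intermediate
5 | (P)-buta-1,2-dienyl(ethyl)zinc | C[CH]=[C@@]=[CH][Zn]CC | intermediate
6 | (1S,2S)-1-[3,4-dimethoxy-5-(triisopropylsilyloxy)phenyl]-2-methylbut-3-yn-1-ol | O[C@H](c1cc(O[Si](C(C)C)(C(C)C)C(C)C)c(OC)c(OC)c1)[C@@H](C)C#C | intermediate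
7 | methyl vinyl ether | C=COC | starting material
8 | hexacarbonylchromium Cr(CO)6 | O=C=[Cr](=C=O)(=C=O)(=C=O)(=C=O)=C=O | starting material
9 | 1-methoxyvinyllithium | [Li]C(=C)OC | intermediate
10 | lithium pentacarbonyl(2-methoxyprop-2-enoyl)chromate | [Li+].C=C(OC)C([O-])=[Cr](=C=O)(=C=O)(=C=O)(=C=O)=C=O | intermediate
11 | tetramethylammonium pentacarbonyl(2-methoxyprop-2-enoyl)chromate | C[N+](C)(C)C.C=C(OC)C([O-])=[Cr](=C=O)(=C=O)(=C=O)(=C=O)=C=O | intermediate
12 | pentacarbonyl[acetoxy(1-methoxyethenyl)methylidene]chromium | C=C(OC)C(OC(C)=O)=[Cr](=C=O)(=C=O)(=C=O)(=C=O)=C=O | intermediate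
13 | pentacarbonyl{(1-methoxyethenyl)[(1S,2S)-1-[3,4-dimethoxy-5-(triisopropylsilyloxy)phenyl]-2-methylbut-3-yn-1-yloxy]methylidene}chromium (zerovalent chromium) | C=C(OC)C(O[C@H](c1cc(O[Si](C(C)C)(C(C)C)C(C)C)c(OC)c(OC)c1)[C@@H](C)C#C)=[Cr](=C=O)(=C=O)(=C=O)(=C=O)=C=O | intermediate
14 | tricarbonylchromium complex of 15, Cr(CO)3 bound η6 to ring A | Oc1cc(OC)c2c(c1)[C@H](C)[C@@H](c1cc(O[Si](C(C)C)(C(C)C)C(C)C)c(OC)c(OC)c1)O2.O=C=[Cr](=C=O)=C=O | intermediate
15 | (2S,3S)-2-[3,4-dimethoxy-5-(triisopropylsilyloxy)phenyl]-7-methoxy-3-methyl-2,3-dihydro-1-benzofuran-5-ol | Oc1cc(OC)c2c(c1)[C@H](C)[C@@H](c1cc(O[Si](C(C)C)(C(C)C)C(C)C)c(OC)c(OC)c1)O2 | intermediate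
16 | (2S,3S)-2-[3,4-dimethoxy-5-(triisopropylsilyloxy)phenyl]-7-methoxy-3-methyl-2,3-dihydro-1-benzofuran-5-yl trifluoromethanesulfonate | O=S(=O)(Oc1cc(OC)c2c(c1)[C@H](C)[C@@H](c1cc(O[Si](C(C)C)(C(C)C)C(C)C)c(OC)c(OC)c1)O2)C(F)(F)F | intermediate
17 | (E)-prop-1-enylboronic acid pinacol ester | C/C=C/B1OC(C)(C)C(C)(C)O1 | starting material
18 | triisopropyl{2,3-dimethoxy-5-[(2S,3S)-7-methoxy-3-methyl-5-[(E)-prop-1-enyl]-2,3-dihydro-1-benzofuran-2-yl]phenoxy}silane | C/C=C/c1cc(OC)c2c(c1)[C@H](C)[C@@H](c1cc(O[Si](C(C)C)(C(C)C)C(C)C)c(OC)c(OC)c1)O2 | intermediate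
19 | 5-[(2S,3S)-7-methoxy-3-methyl-5-[(E)-prop-1-enyl]-2,3-dihydro-1-benzofuran-2-yl]-2,3-dimethoxyphenol (CNP0299956.1) | C/C=C/c1cc(OC)c2c(c1)[C@H](C)[C@@H](c1cc(O)c(OC)c(OC)c1)O2 | target

**Step count and risks**

Total steps: 9. Longest linear sequence: 7 (steps 1, 3, 5, 6, 7, 8, 9).

Steps most likely to fail:

1. Step 6. The inserted vinylcarbene may be diverted before CO insertion (cyclobutenone or furan formation). The electron-rich benzylic C–O bond of the carbene ether may ionise on heating, with loss of the alkoxy group and of the C2 configuration. Intermolecular alkyne insertion may give oligomers. Fallback: ring A is taken from a preformed arene and only the dihydrofuran ring is built, setting out from 2. The imide (4S)-4-benzyl-3-{[5-bromo-3-methoxy-2-(methoxymethoxy)phenyl]acetyl}oxazolidin-2-one F1 (from the arylacetic acid, PivCl, Et3N, then lithiated (S)-4-benzyloxazolidin-2-one) is enolised with Bu2BOTf and i-Pr2NEt and added to 2 in an Evans syn-aldol reaction to give the aldol adduct F2, in which the auxiliary fixes the later C3. LiBH4 removes the auxiliary and gives the 1,3-diol F3. HCl in MeOH takes off the methoxymethyl group, and the freed phenol should close onto the benzylic cation to give the 2,3-trans 3-hydroxymethyl dihydrobenzofuran F4, the C3 substituent directing the new C2–O bond trans. TsCl and pyridine give the tosylate F5, and LiEt3BH should reduce it to the 5-bromo-3-methyl dihydrobenzofuran F6. Suzuki–Miyaura coupling of F6 with 17 under the conditions of step 8 comes back to the route at 18.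

2. Step 5. The acyloxycarbene may decompose, or the alcohol may add in conjugate fashion to the enol-ether carbene, before the hindered secondary alcohol exchanges at the carbene carbon. Fallback: the alcohol is joined to the carbene oxygen through silicon instead of by alkoxy exchange, setting out from 6 and 11. Treatment of 6 with excess Me2SiCl2 and Et3N gives the chlorodimethylsilyl ether F7. O-Silylation of 11 with F7 at −40 °C gives the siloxycarbene complex F8. On warming in THF this should undergo the same tether-directed benzannulation to the siloxane-bridged phenol F9 (seven-membered dioxasilepine ring, C5 hydroxyl free). TsOH in MeOH under argon cleaves the siloxane to the hydroquinone diol F10, and continued acid treatment should close the C7a hydroxyl onto the benzylic cation trans to the C3 methyl, coming back to the route at 15.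

3. Step 3. Anti selectivity may erode with an aromatic aldehyde, and the allenylzinc from a terminal-alkyne mesylate may partly racemise, so chirality transfer would be incomplete. Fallback: the alkyne is made after the two stereocentres instead of with them, setting out from 2. Brown crotylboration with (E)-crotyldiisopinocampheylborane of the (+)-α-pinene series (from (−)-Ipc2BOMe) should give the anti homoallylic alcohol F11. TESOTf and 2,6-lutidine give the triethylsilyl ether F12. Lemieux–Johnson cleavage (OsO4 cat., NaIO4, 2,6-lutidine, dioxane/H2O) gives the aldehyde F13. Ohira–Bestmann homologation (dimethyl (1-diazo-2-oxopropyl)phosphonate, K2CO3, MeOH, 0 °C) gives the silyl-protected alkyne F14. PPTS in MeOH removes the triethylsilyl group and returns to the route at 6.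

**Further compounds**

F1 | step 6 | (4S)-4-benzyl-3-{[5-bromo-3-methoxy-2-(methoxymethoxy)phenyl]acetyl}oxazolidin-2-one | COCOc1c(OC)cc(Br)cc1CC(=O)N1C(=O)OC[C@@H]1Cc1ccccc1
F2 | step 6 | (4S)-4-benzyl-3-{(2S,3S)-2-[5-bromo-3-methoxy-2-(methoxymethoxy)phenyl]-3-[3,4-dimethoxy-5-(triisopropylsilyloxy)phenyl]-3-hydroxypropanoyl}oxazolidin-2-one | O=C([C@@H](c1cc(Br)cc(OC)c1OCOC)[C@H](O)c1cc(O[Si](C(C)C)(C(C)C)C(C)C)c(OC)c(OC)c1)N1C(=O)OC[C@@H]1Cc1ccccc1
F3 | step 6 | (1S,2R)-2-[5-bromo-3-methoxy-2-(methoxymethoxy)phenyl]-1-[3,4-dimethoxy-5-(triisopropylsilyloxy)phenyl]propane-1,3-diol | OC[C@@H](c1cc(Br)cc(OC)c1OCOC)[C@H](O)c1cc(O[Si](C(C)C)(C(C)C)C(C)C)c(OC)c(OC)c1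
F4 | step 6 | [(2S,3R)-5-bromo-2-[3,4-dimethoxy-5-(triisopropylsilyloxy)phenyl]-7-methoxy-2,3-dihydro-1-benzofuran-3-yl]methanol | Brc1cc(OC)c2c(c1)[C@H](CO)[C@@H](c1cc(O[Si](C(C)C)(C(C)C)C(C)C)c(OC)c(OC)c1)O2
F5 | step 6 | [(2S,3R)-5-bromo-2-[3,4-dimethoxy-5-(triisopropylsilyloxy)phenyl]-7-methoxy-2,3-dihydro-1-benzofuran-3-yl]methyl 4-methylbenzenesulfonate | Brc1cc(OC)c2c(c1)[C@H](COS(=O)(=O)c1ccc(C)cc1)[C@@H](c1cc(O[Si](C(C)C)(C(C)C)C(C)C)c(OC)c(OC)c1)O2
F6 | step 6 | (2S,3S)-5-bromo-2-[3,4-dimethoxy-5-(triisopropylsilyloxy)phenyl]-7-methoxy-3-methyl-2,3-dihydro-1-benzofuran | Brc1cc(OC)c2c(c1)[C@H](C)[C@@H](c1cc(O[Si](C(C)C)(C(C)C)C(C)C)c(OC)c(OC)c1)O2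
F7 | step 5 | chloro{[(1S,2S)-1-[3,4-dimethoxy-5-(triisopropylsilyloxy)phenyl]-2-methylbut-3-yn-1-yl]oxy}dimethylsilane | C[Si](C)(Cl)O[C@H](c1cc(O[Si](C(C)C)(C(C)C)C(C)C)c(OC)c(OC)c1)[C@@H](C)C#C
F8 | step 5 | pentacarbonyl{(1-methoxyethenyl)[({[(1S,2S)-1-[3,4-dimethoxy-5-(triisopropylsilyloxy)phenyl]-2-methylbut-3-yn-1-yl]oxy}dimethylsilyl)oxy]methylidene}chromium | C=C(OC)C(O[Si](C)(C)O[C@H](c1cc(O[Si](C(C)C)(C(C)C)C(C)C)c(OC)c(OC)c1)[C@@H](C)C#C)=[Cr](=C=O)(=C=O)(=C=O)(=C=O)=C=O
F9 | step 5 | (4S,5S)-4-[3,4-dimethoxy-5-(triisopropylsilyloxy)phenyl]-9-methoxy-2,2,5-trimethyl-4,5-dihydro-1,3,2-benzodioxasilepin-7-ol | Oc1cc(OC)c2c(c1)[C@H](C)[C@@H](c1cc(O[Si](C(C)C)(C(C)C)C(C)C)c(OC)c(OC)c1)O[Si](C)(C)O2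
F10 | step 5 | 2-[(1S,2S)-1-[3,4-dimethoxy-5-(triisopropylsilyloxy)phenyl]-1-hydroxypropan-2-yl]-6-methoxybenzene-1,4-diol | Oc1cc(OC)c(O)c(c1)[C@H](C)[C@@H](c1cc(O[Si](C(C)C)(C(C)C)C(C)C)c(OC)c(OC)c1)O
F11 | step 3 | (1S,2S)-1-[3,4-dimethoxy-5-(triisopropylsilyloxy)phenyl]-2-methylbut-3-en-1-ol | O[C@H](c1cc(O[Si](C(C)C)(C(C)C)C(C)C)c(OC)c(OC)c1)[C@@H](C)C=C
F12 | step 3 | {[(1S,2S)-1-[3,4-dimethoxy-5-(triisopropylsilyloxy)phenyl]-2-methylbut-3-en-1-yl]oxy}triethylsilane | CC[Si](CC)(CC)O[C@H](c1cc(O[Si](C(C)C)(C(C)C)C(C)C)c(OC)c(OC)c1)[C@@H](C)C=C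
F13 | step 3 | (2R,3S)-3-[3,4-dimethoxy-5-(triisopropylsilyloxy)phenyl]-2-methyl-3-(triethylsilyloxy)propanal | CC[Si](CC)(CC)O[C@H](c1cc(O[Si](C(C)C)(C(C)C)C(C)C)c(OC)c(OC)c1)[C@@H](C)C=O
F14 | step 3 | {[(1S,2S)-1-[3,4-dimethoxy-5-(triisopropylsilyloxy)phenyl]-2-methylbut-3-yn-1-yl]oxy}triethylsilane | CC[Si](CC)(CC)O[C@H](c1cc(O[Si](C(C)C)(C(C)C)C(C)C)c(OC)c(OC)c1)[C@@H](C)C#C
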